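We follow one ratio through this flask: the partner that goes to target against the partner that goes to second product.

    partner + catalyst intermediate A → free catalyst + target (k1 = 360 /M/h)
    target ⇌ isomer of the product (K2 = 2.7, k2 = 0.026 /h)
    second substrate + free catalyst ⇌ catalyst intermediate B (K3 = 250 /M, k3 = 4100 /M/h)
    starting material + free catalyst ⇌ catalyst intermediate A (K4 = 400 /M, k4 = 19000 /M/h)
    partner + catalyst intermediate B → free catalyst + second product (k5 = 4200 /M/h)

starting material 10 mM; second substrate 10.0 mM; partner 6.00 mM (fed, over 3.0 d); free catalyst 100 µM; time 15 d

- the reaction counts as stopped when no species that holds the starting material changes by six tenths of a point or more over the second half of the time
- run time (flask): 15 d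

- at 15 d, what has stopped the reaction, if anything has (all of the starting material has reacted / the partner has run out first / it is still moving / no working catalyst is left / forward and back rates have come level)
- how much of the starting material has reacted by 15 d
- how much target there is at 15 d, in percent of the starting material charged

The partner is the limiting reagent, since its 6.00 mM stands against 20.0 mM of the two substrates. Even if the whole catalyst charge sat as intermediate A, the slower of the two captures, its half-life would be 19.3 h, short against 15 d, so we expect it used up and ask how it divides.

Partner concentration cancels from the ratio of the two capture rates, and if both intermediates stay at binding equilibrium, free catalyst cancels too. What remains is the selectivity factor, k1 K4 over k5 K3, 0.137, times starting material over second substrate. It follows that the part of the starting material left equals the part of the second substrate left, raised to the selectivity factor, while the two amounts consumed add up to the partner charge. Each depends on the other, so we iterate, putting each row's answer into the next: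

- ratio at the charges: second substrate left 100%, starting material reacted 0.724 mM
- first round: second substrate left 47.2%, starting material reacted 0.977 mM
- second round: second substrate left 49.8%, starting material reacted 0.912 mM
- third round: second substrate left 49.1%, starting material reacted 0.929 mM

The top row keeps the opening ratio and gives 0.724 mM reacted, less than the 0.929 mM of the last row. The first round hands the rest of the partner to the second substrate, which falls to 47.2% left, lower than the 49.1% of the third round, and this remainder, raised to the selectivity factor, gives 0.977 mM reacted, more than the last row. The last two rows differ by 0.0170 mM, so we commit to 9.29% reacted. The relaxation half-life of target and isomer, 0.811 d, is short against 15 d, so target keeps one part in 3.70, or 2.51% of the charge.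

The forecast likewise says the partner has run out first, with 9.3% reacted and 2.5% target, on the ground that “intermediate B takes it far faster than intermediate A”.

The flask gives the partner has run out first, with 10.8% reacted and 2.76% target. In the flask, capture by intermediate B had done half of its turnover by 1.78 d, and the partner stood at 12.2% at 3.00 d and 0% at 7.50 d. Between those times target turned into isomer, which rose from 3.71% to 7.35%. The parts left in the flask, 89% and 50%, give a read exponent of 0.165, above our 0.137. The neighbour with 6.0 mM of second substrate kept 30% of it, for which 0.137 puts starting material at 84.8% left, the flask's reading at 82.0%, and the neighbour holds 81%.

(The numbers of this flask are assumed.)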